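(The numbers were drawn at random within sensible limits; the rest is arithmetic.)

**Easy step.** In this flask each reagent consumed takes one dissolved substrate with it, so c(reagent) minus the substrate remaining, solid or dissolved, stays at 0.100 M.

    solid substrate ⇌ dissolved substrate, rate k1*(cs1 - [dissolved substrate]) while solid is left; crystals form when [dissolved substrate] > cs1 (cs1 = 0.062 M, k1 = 0.061 min⁻¹)
    dissolved substrate + reagent → target (k2 = 0.027 L mol⁻¹ min⁻¹)
    solid product ⇌ target, rate k3*(cs3 - [target]) while solid is left; crystals form when [target] > cs3 (cs3 = 20 mM, k3 = 0.67 min⁻¹)

solid substrate 0.10 M; reagent 0.200 M; time 15 h

- target is meant together with its solid product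
- solid, in amounts per volume of the solution: solid substrate, solid product
- at the start none of the solid substrate is in solution
- dissolved substrate means what is dissolved; the solid is not counted in it
- run time (flask): 15 h

- target and solid product together at 15 h, in percent of the solid substrate charged
- concentration of dissolved substrate in solution at 15 h, in percent of saturation

The reaction step has no back direction and y counts target and solid product together, so I leave crystallisation out.

**Solid stage.** Dissolution has coefficient 0.061 min⁻¹, and it is faster than the pseudo-first-order loss of dissolved substrate, 0.00540 min⁻¹. So c(dissolved substrate) climbs, with a time constant of about 15.1 min, toward the level where the two balance, 0.0570 M. At that level reagent decays first-order, and the solid lasts until 0.0430 M has reacted. Counting the rise, that takes 2.90 h. This crossing time, when the solid is used up and plain second-order kinetics takes over, is what I carry.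

**Tail stage.** From the crossing to 15 h, c(reagent)/c(dissolved substrate) grows exponentially with constant k2 times the excess, reaching 19.6. That gives y = 94.6% and sat = 8.69%.

**Second way.** If I dissolve the whole charge at the start and use the same law, y stays below 95.4%. The two ways part by 0.78 percentage points. This second way is the one that cheats, since it holds 0.10 M in solution against a solubility of 0.062 M.

**The run.** The forecast gives y = 94.6% (93.5% to 95.5%) and sat = 8.7% (7.5% to 10.5%), noting that “the reaction is irreversible and target and solid product are counted together”. The simulation gives y = 94.7% and sat = 8.62%.

**Not at rest.** In the flask, solid substrate stands at 20.9% at 1.50 h, before the crossing, and at 0% at 7.50 h, after it. For the neighbour with 0.080 M of reagent, the same reckoning puts the crossing at 7.45 h and y at 58.2%, and that neighbour gives 58.3%. The flask itself is still moving at 15 h: y reaches 99.6% at 30.0 h and 100% at 150 h, ten times the time, while reagent falls from 52.7% to 50.0% of its charge.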